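**Plan**
- Retrosynthesis: the C13–C16 bond is traced back to a C12–C16 bond (reverse 1,2-acyl shift); then C12–C13 and C8–C14 are cut together (Diels–Alder), which turns C8, C9, C11, C12, C16 and C15 into a guaiacol ring. Further cuts: C3–C4 (aldol), C10–C1 and the lactone C–O (organocerium addition/lactonisation), C4–C5 (enolate alkylation), C9–C10 (Friedel–Crafts), C6–aryl (conjugate arylation).
- Enabling feature: in ring C the atoms C8–C9–C11–C12 can act as a diene and C13–C14 as the dienophile, because C8 and C12 are flanked by C15 (carbinol) and C16 (methylidene carbon), which map onto the two oxygen-bearing carbons of an o-quinone monoketal. The aromatic C12–C16 bond is a temporary ring bond that is moved to C13 afterwards.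
- Forward order: aryl ring (future C8, C9, C11, C12, C15, C16), ring B (indanone), 19,10-lactone, ring A, dearomatisation, ring C by Diels–Alder (bicyclo[2.2.2]octenone), ring D by shift of C16 from C12 to C13, then C17 and the C15 hydroxyl.
- Stereochemistry: C6 from a rhodium-catalysed asymmetric arylation; C5, C10 and C4 by substrate control from C6; C3 by K-Selectride; C8 by the facial selectivity of the cycloaddition (C13 then follows from the bridged topology); C9 by hydrogenation; C15 by Luche reduction.

Key step: step 16

Remark (conventions): gibberellane numbering is used for every intermediate (C7 = carboxyl carbon on C6, C18 = methyl on C4, C19 = lactone carbonyl on C4, C17 = methylidene carbon). α is the face of ring B that carries the lactone oxygen on C10; β is the face that carries C7.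
Remark (chemistry): in step 1 the enantiomer of the diene ligand is assumed to be the one that delivers the S product. Epimer mixtures at C4 (compounds 9 to 13) and at C3 (compound 14) converge in steps 8 to 10.

Step 1
Reactants: 1 (2,3-dimethoxyphenyl)boronic acid; 2 di-tert-butyl fumarate
Product: 3 di-tert-butyl (S)-2-(2,3-dimethoxyphenyl)succinate
Conditions: [RhCl(C2H4)2]2 (cat.), 2,5-diphenylbicyclo[2.2.2]octa-2,5-diene (single enantiomer), KOH (cat.), dioxane/H2O, 50 °C
Reagents that add atoms: none
Why: Hayashi–Miyaura rhodium-catalysed asymmetric 1,4-addition of an arylboronic acid to a fumarate; the chiral diene–rhodium complex selects one enantiotopic face of the alkene and sets C6 (S).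

Step 2
Reactants: 3 di-tert-butyl (S)-2-(2,3-dimethoxyphenyl)succinate
Product: 5 (S)-6,7-dimethoxy-3-oxoindane-1-carboxylic acid, via diacid 4 (not isolated)
Conditions: CF3CO2H, CH2Cl2, rt; evaporate; (CF3CO)2O, CH2Cl2, 0 °C → rt
Reagents that add atoms: none
Why: acidolysis of both tert-butyl esters, then intramolecular Friedel–Crafts acylation through the mixed anhydride; only the CH2-bound carboxyl can reach the ring (five-membered ring B), and it attacks the free ortho position para to a methoxy group, leaving C6 untouched.

Step 3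
Reactants: 5 (S)-6,7-dimethoxy-3-oxoindane-1-carboxylic acid
Product: 6 (S)-6-hydroxy-7-methoxy-3-oxoindane-1-carboxylic acid
Conditions: NaSEt, DMF, 110 °C; then aq. HCl
Reagents that add atoms: none
Why: nucleophilic (SN2) O-demethylation by thiolate should be selective for the C16 methoxy group para to the acyl-bearing ring carbon, whose phenoxide is a vinylogous carboxylate; the C7 carboxylate keeps C6 non-enolisable.

Step 4
Reactants: 6 (S)-6-hydroxy-7-methoxy-3-oxoindane-1-carboxylic acid
Product: 7 (S)-6-benzyloxy-7-methoxy-3-oxoindane-1-carboxylic acid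
Conditions: BnBr (1.05 equiv), K2CO3, acetone, 55 °C; then aq. HCl
Reagents that add atoms: benzyl bromide, BrCc1ccccc1
Why: Williamson etherification in which the phenoxide is far more nucleophilic than the carboxylate, so that C7 stays a carboxylate and C6 cannot enolise.

Step 5
Reactants: 7 (S)-6-benzyloxy-7-methoxy-3-oxoindane-1-carboxylic acid; 8 methyl 2-bromopropanoate (racemic)
Product: 9 (1S,2S)-6-benzyloxy-7-methoxy-2-(1-methoxy-1-oxopropan-2-yl)-3-oxoindane-1-carboxylic acid (C5/C6 trans; C4 epimers)
Conditions: LiN(i-Pr)2 (2.2 equiv), THF/DMPU, −78 °C; then 8, −78 → −20 °C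
Reagents that add atoms: none
Why: alkylation of the carboxylate/ketone-enolate dianion (the carboxylate blocks deprotonation at C6, so only C5 is enolised); the electrophile enters anti to the C6 carboxylate and sets C5 trans to C6.

Step 6
Reactants: 9 trans keto acid; 10 but-3-en-1-ylmagnesium bromide
Product: 12 butenyl γ-lactone acid (C10 quaternary; C4 epimers), via hydroxy ester 11 (not isolated)
Conditions: CeCl3, excess 10, THF, −78 → 0 °C; aq. NH4Cl, rt
Reagents that add atoms: none
Why: organocerium 1,2-addition to the enolisable ketone from the face anti to the C5 side chain sets C10 (C1 β, O α), and the alkoxide, now cis to the C19 ester, lactonises spontaneously.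

Step 7
Reactants: 12 butenyl γ-lactone acid
Product: 13 lactone aldehyde (C10 chain CH2CH2CHO)
Conditions: OsO4 (cat.), NaIO4, 2,6-lutidine, dioxane/H2O, rt
Reagents that add atoms: osmium tetroxide, O=[Os](=O)(=O)=O (oxygen carrier); sodium periodate, [Na+].[O-]I(=O)(=O)=O (terminal oxidant that supplies the aldehyde oxygen)
Why: Lemieux–Johnson cleavage of the terminal alkene gives the C3 aldehyde under buffered conditions that should not ionise the benzylic lactone.

Step 8
Reactants: 13 lactone aldehyde
Product: 14 ring A aldol product (3-hydroxy tetracycle; C3 epimers)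
Conditions: K2CO3, MeOH, rt; then aq. citric acid
Reagents that add atoms: none
Why: intramolecular aldol addition of the lactone enolate (C4) to the C3 aldehyde, the reverse of the known base-induced retro-aldol of 3-hydroxy gibberellin lactones, closes ring A; C4 is fixed by the bridged lactone geometry and the C7 carboxylate prevents C6 from competing as a nucleophile.

Step 9
Reactants: 14 ring A aldol product
Product: 15 3-ketone
Conditions: Dess–Martin periodinane, NaHCO3, CH2Cl2, rt
Reagents that add atoms: none
Why: Dess–Martin oxidation of the secondary alcohol converges both C3 epimers to one β-keto lactone that cannot enolise at C4.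

Step 10
Reactants: 15 3-ketone
Product: 16 3β-alcohol
Conditions: KBH(s-Bu)3 (K-Selectride), THF, −78 °C
Reagents that add atoms: none
Why: the bulky trialkylborohydride attacks the C3 ketone along the equatorial trajectory and should give the axial 3β-alcohol, as is known for 3-oxo gibberellin lactones.

Step 11
Reactants: 16 3β-alcohol
Product: 17 2-(trimethylsilyl)ethyl ester
Conditions: Me3SiCH2CH2OH (excess), EDC·HCl, DMAP, CH2Cl2, rt
Reagents that add atoms: 2-(trimethylsilyl)ethanol, C[Si](C)(C)CCO
Why: Steglich-type carbodiimide esterification; the hindered axial C3 hydroxyl should not compete with the primary alcohol used in excess.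

Step 12
Reactants: 17 2-(trimethylsilyl)ethyl ester
Product: 18 3-O-TBS ether
Conditions: t-BuMe2SiCl, imidazole, DMAP, DMF, 50 °C
Reagents that add atoms: tert-butyldimethylsilyl chloride, CC(C)(C)[Si](C)(C)Cl
Why: silylation of the secondary alcohol without a Lewis acid (a silyl triflate is avoided because the tertiary benzylic lactone could ionise).

Step 13
Reactants: 18 3-O-TBS ether
Product: 19 phenol (C16–OH)
Conditions: H2 (1 atm), Pd/C, EtOAc, rt
Reagents that add atoms: none
Why: hydrogenolysis of the aryl benzyl ether under neutral conditions, under which the tertiary benzylic lactone C–O bond should persist.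

Step 14
Reactants: 19 phenol
Product: 20 masked o-benzoquinone (C16 ketone; C15 dimethyl ketal; 8,9:11,12-diene)
Conditions: PhI(OAc)2, KHCO3, MeOH, 0 °C
Reagents that add atoms: methanol, CO
Why: oxidative dearomatisation of a 2-methoxyphenol by the trivalent iodine reagent (Wessely-type); methanol adds at the methoxy-bearing ortho carbon C15, and the substituents on C8 and C9 block the usual self-dimerisation so that the dienone can be isolated.

Step 15
Reactants: 21 acetyltrimethylsilane
Product: 22 trimethyl{[1-(trimethylsilyl)ethenyl]oxy}silane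
Conditions: LiN(i-Pr)2, THF, −78 °C; then Me3SiCl
Reagents that add atoms: chlorotrimethylsilane, C[Si](C)(C)Cl
Why: kinetic enolisation of the acylsilane and O-silylation give the silyl enol ether.

Step 16
Reactants: 20 masked o-benzoquinone; 22 trimethyl{[1-(trimethylsilyl)ethenyl]oxy}silane
Product: 23 Diels–Alder adduct (bicyclo[2.2.2]octenone; new bonds C12–C13 and C8–C14; C13 bears SiMe3 and OSiMe3)
Conditions: excess 22, toluene, 90 °C, sealed tube
Reagents that add atoms: none
Why: The electron-poor cyclohexa-2,4-dienone 20 reacts as the 4π partner (C8=C9–C11=C12) with the electron-rich enol ether 22 in a polar, asynchronous inverse-electron-demand Diels–Alder reaction, the closest precedent being the cycloadditions of masked o-benzoquinones with enol ethers. The cycloaddition closes ring C (C8–C9–C11–C12–C13–C14) intermolecularly as part of a bicyclo[2.2.2]octenone whose third bridge is the old arene unit C15–C16, so C16 is still tied to C12 and is moved to C13 in step 18. The nucleophilic CH2 terminus of 22 (C14) bonds to C8, the δ-carbon and most electrophilic terminus of the dienone, and the fully substituted carbon (C13) bonds to the unhindered C12 next to the carbonyl; this is the innate regiochemistry of masked o-benzoquinones and is reinforced by sterics. C8 is the new permanent stereocentre: the dienophile should approach the α face, which carries only H6 and the lactone oxygen, and avoid the β face screened by the C7 ester on C6 and the C1 methylene on C10, which places C14 α as in the target; C12 follows from the suprafacial addition and the configuration at C13 is irrelevant because C13 is reorganised in step 18. Self-dimerisation of 20 is suppressed by the substituents on C8 and C9, and the reaction is run in an aprotic solvent because 22 is solvolysed by methanol.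

Step 17
Reactants: 23 Diels–Alder adduct
Product: 24 dihydro adduct (9β-H)
Conditions: H2 (1–4 atm), [Ir(cod)(PCy3)(py)]PF6 (cat.), CH2Cl2, rt
Reagents that add atoms: none
Why: homogeneous syn-hydrogenation of the hindered trisubstituted alkene with Crabtree's catalyst should occur from the β face, where the coordinating groups lie (C7 ester carbonyl, C15 methoxy, C16 carbonyl), while the α face is screened by the geminal silyl and silyloxy groups on C13; this sets C9.

Step 18
Reactants: 24 dihydro adduct
Product: 26 13-O-trimethylsilyl ketol (bicyclo[3.2.1]octane rings C and D; C16 ketone; C15 dimethyl ketal), via cyclopropanolate 25 (not isolated)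
Conditions: KOt-Bu (0.2 equiv), t-BuOH (2 equiv), THF, −40 → 0 °C
Reagents that add atoms: none
Why: Proposed new method: tert-butoxide removes the O-silyl group of 24, the resulting β-keto α-silyl alkoxide undergoes a [1,2]-Brook rearrangement and the emerging C13 carbanion adds to the adjacent C16 carbonyl to give cyclopropanolate 25, which opens by cleavage of the strained C12–C16 bond with protonation of C12 by tert-butanol (regenerating tert-butoxide), so that the C16 acyl group moves from C12 to C13 and C13 keeps its oxygen as the trimethylsilyl ether; the closest known reactions are the Brook-rearrangement-mediated formation of cyclopropane-1,2-diol monosilyl ethers from acylsilane–ketone enolate adducts and the base-induced homoenolate-type opening of cyclopropanols; the direction is unambiguous because only the C16 oxygen is an alkoxide, the saturated C9–C11 bond rules out a vinylogous elimination of the C10 lactone oxygen, the configuration of C13 is dictated by the bicyclo[3.2.1] topology, and the O-silyl group blocks α-ketol isomerisation.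

Step 19
Reactants: 26 13-O-trimethylsilyl ketol
Product: 27 16-methylidene compound
Conditions: Zn, CH2Br2, TiCl4, THF/CH2Cl2, 0 °C → rt
Reagents that add atoms: dibromomethane, BrCBr
Why: Takai–Lombardo methylenation, a non-basic zinc/titanium methylene transfer used for base-sensitive 16-oxo gibberellin-type ketones, should convert the non-enolisable C16 ketone into the exocyclic alkene without touching ester, lactone or ketal.

Step 20
Reactants: 27 16-methylidene compound
Product: 28 13-hydroxy-15-oxo enone
Conditions: 1 M aq. HCl, THF, 0 °C → rt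
Reagents that add atoms: water, O
Why: acid hydrolysis of the allylic dimethyl ketal (through the methoxy-substituted allyl cation) and of the tertiary trimethylsilyl ether; the secondary TBS ether and the ester should survive, and the electron-poor enone is not prone to acid-induced Wagner–Meerwein rearrangement.

Step 21
Reactants: 28 13-hydroxy-15-oxo enone
Product: 29 3-O-TBS 2-(trimethylsilyl)ethyl ester of the target gibberellin
Conditions: NaBH4, CeCl3·7H2O, MeOH, −78 °C
Reagents that add atoms: none
Why: Luche 1,2-reduction; hydride should approach the C15 carbonyl from the exo face (the side of the C14 bridge), away from the C9–C11–C12 bridge, giving the C15 alcohol with the hydroxyl turned toward C9/C11/C12 as in the target.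

Step 22
Reactants: 29 3-O-TBS 2-(trimethylsilyl)ethyl ester of the target gibberellin
Product: 30 target gibberellin (3β,13,15-trihydroxy-16-methylidene 19,10-lactone 7-carboxylic acid; 15-hydroxyl on the side of the C9–C11–C12 bridge)
Conditions: Bu4NF, THF, 0 °C → rt; aq. NH4Cl
Reagents that add atoms: none
Why: fluoride cleaves the TBS ether and the 2-(trimethylsilyl)ethyl ester (β-elimination with loss of ethene) in one non-acidic operation that should spare the 13-hydroxy-16-ene and the 3-hydroxy lactone.

**Compound list**
1 | (2,3-dimethoxyphenyl)boronic acid | COc1cccc(B(O)O)c1OC | starting material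
2 | di-tert-butyl fumarate | CC(C)(C)OC(=O)/C=C/C(=O)OC(C)(C)C | starting material
3 | di-tert-butyl (S)-2-(2,3-dimethoxyphenyl)succinate | COc1cccc([C@H](CC(=O)OC(C)(C)C)C(=O)OC(C)(C)C)c1OC | intermediate
4 | (S)-2-(2,3-dimethoxyphenyl)succinic acid | COc1cccc([C@H](CC(=O)O)C(=O)O)c1OC | intermediate (not isolated)
5 | (S)-6,7-dimethoxy-3-oxoindane-1-carboxylic acid | COc1c3c(ccc1OC)C(=O)C[C@@H]3C(=O)O | intermediate
6 | (S)-6-hydroxy-7-methoxy-3-oxoindane-1-carboxylic acid | COc1c3c(ccc1O)C(=O)C[C@@H]3C(=O)O | intermediate
7 | (S)-6-benzyloxy-7-methoxy-3-oxoindane-1-carboxylic acid | COc1c3c(ccc1OCc4ccccc4)C(=O)C[C@@H]3C(=O)O | intermediate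
8 | methyl 2-bromopropanoate (racemic) | COC(=O)C(C)Br | starting material
9 | (1S,2S)-6-benzyloxy-7-methoxy-2-(1-methoxy-1-oxopropan-2-yl)-3-oxoindane-1-carboxylic acid (C5/C6 trans; C4 epimers) | COc1c3c(ccc1OCc4ccccc4)C(=O)[C@@H](C(C)C(=O)OC)[C@@H]3C(=O)O | intermediate
10 | but-3-en-1-ylmagnesium bromide | C=CCC[Mg]Br | starting material
11 | hydroxy ester: C10 tertiary alcohol with the but-3-enyl group on the β face and OH cis to the C5 side chain (C4 epimers) | COc1c3c(ccc1OCc4ccccc4)[C@](O)(CCC=C)[C@@H](C(C)C(=O)OC)[C@@H]3C(=O)O | intermediate (not isolated)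
12 | butenyl γ-lactone acid: lactone C10–O–C19(=O)–C4H(CH3)–C5, C10 but-3-enyl, C6 carboxylic acid, 15-methoxy-16-benzyloxy arene (C4 epimers) | COc1c3c(ccc1OCc4ccccc4)[C@@]1(CCC=C)OC(=O)C(C)[C@H]1[C@@H]3C(=O)O | intermediate
13 | lactone aldehyde: as 12 with a 3-oxopropyl chain on C10 (C4 epimers) | COc1c3c(ccc1OCc4ccccc4)[C@@]1(CCC=O)OC(=O)C(C)[C@H]1[C@@H]3C(=O)O | intermediate
14 | ring A aldol product: rings A and B with the 19,10-lactone, benzene ring C (15-OMe, 16-OBn), 7-acid, 3-hydroxy (C3 epimers) | COc1c3c(ccc1OCc4ccccc4)[C@@]12CCC(O)[C@@](C)(C(=O)O1)[C@H]2[C@@H]3C(=O)O | intermediate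
15 | 3-ketone of 14 | COc1c3c(ccc1OCc4ccccc4)[C@@]12CCC(=O)[C@@](C)(C(=O)O1)[C@H]2[C@@H]3C(=O)O | intermediate
16 | 3β-alcohol | COc1c3c(ccc1OCc4ccccc4)[C@@]12CC[C@H](O)[C@@](C)(C(=O)O1)[C@H]2[C@@H]3C(=O)O | intermediate
17 | 2-(trimethylsilyl)ethyl ester of 16 | COc1c3c(ccc1OCc4ccccc4)[C@@]12CC[C@H](O)[C@@](C)(C(=O)O1)[C@H]2[C@@H]3C(=O)OCC[Si](C)(C)C | intermediate
18 | 3-O-TBS ether of 17 | COc1c3c(ccc1OCc4ccccc4)[C@@]12CC[C@H](O[Si](C)(C)C(C)(C)C)[C@@](C)(C(=O)O1)[C@H]2[C@@H]3C(=O)OCC[Si](C)(C)C | intermediate
19 | phenol (C16–OH, C15–OMe) | COc1c3c(ccc1O)[C@@]12CC[C@H](O[Si](C)(C)C(C)(C)C)[C@@](C)(C(=O)O1)[C@H]2[C@@H]3C(=O)OCC[Si](C)(C)C | intermediate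
20 | masked o-benzoquinone: C16 ketone, C15 dimethyl ketal, C8=C9 and C11=C12 | COC1(OC)C3=C(C=CC1=O)[C@@]12CC[C@H](O[Si](C)(C)C(C)(C)C)[C@@](C)(C(=O)O1)[C@H]2[C@@H]3C(=O)OCC[Si](C)(C)C | intermediate
21 | acetyltrimethylsilane | CC(=O)[Si](C)(C)C | starting material
22 | trimethyl{[1-(trimethylsilyl)ethenyl]oxy}silane | C=C(O[Si](C)(C)C)[Si](C)(C)C | intermediate
23 | Diels–Alder adduct: bicyclo[2.2.2]oct-9(11)-ene, C14 α, C16 ketone on C12, C15 dimethyl ketal, C13 bearing SiMe3 and OSiMe3 (configuration at C13 not specified) | O=C1C(OC)(OC)[C@]23CC(O[Si](C)(C)C)([Si](C)(C)C)[C@H]1C=C2[C@@]12CC[C@H](O[Si](C)(C)C(C)(C)C)[C@@](C)(C(=O)O1)[C@H]2[C@@H]3C(=O)OCC[Si](C)(C)C | intermediate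
24 | dihydro adduct (9β-H) | O=C1C(OC)(OC)[C@]23CC(O[Si](C)(C)C)([Si](C)(C)C)[C@H]1C[C@H]2[C@@]12CC[C@H](O[Si](C)(C)C(C)(C)C)[C@@](C)(C(=O)O1)[C@H]2[C@@H]3C(=O)OCC[Si](C)(C)C | intermediate
25 | cyclopropanol (present as its potassium alkoxide): three-membered ring C12–C13–C16, C16–OH, C13–OSiMe3 | O[C@]15C(OC)(OC)[C@]23C[C@@]1(O[Si](C)(C)C)[C@H]5C[C@H]2[C@@]12CC[C@H](O[Si](C)(C)C(C)(C)C)[C@@](C)(C(=O)O1)[C@H]2[C@@H]3C(=O)OCC[Si](C)(C)C | intermediate (not isolated)
26 | 13-O-trimethylsilyl ketol: bicyclo[3.2.1]octane rings C and D, C16 ketone, C15 dimethyl ketal | O=C1C(OC)(OC)[C@]23C[C@@]1(O[Si](C)(C)C)CC[C@H]2[C@@]12CC[C@H](O[Si](C)(C)C(C)(C)C)[C@@](C)(C(=O)O1)[C@H]2[C@@H]3C(=O)OCC[Si](C)(C)C | intermediate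
27 | 16-methylidene compound (15,15-dimethoxy, 13-OSiMe3) | C=C1C(OC)(OC)[C@]23C[C@@]1(O[Si](C)(C)C)CC[C@H]2[C@@]12CC[C@H](O[Si](C)(C)C(C)(C)C)[C@@](C)(C(=O)O1)[C@H]2[C@@H]3C(=O)OCC[Si](C)(C)C | intermediate
28 | 13-hydroxy-15-oxo-16-ene enone | C=C1C(=O)[C@]23C[C@@]1(O)CC[C@H]2[C@@]12CC[C@H](O[Si](C)(C)C(C)(C)C)[C@@](C)(C(=O)O1)[C@H]2[C@@H]3C(=O)OCC[Si](C)(C)C | intermediate
29 | 3-O-TBS 2-(trimethylsilyl)ethyl ester of the target gibberellin | C=C1[C@@H](O)[C@]23C[C@@]1(O)CC[C@H]2[C@@]12CC[C@H](O[Si](C)(C)C(C)(C)C)[C@@](C)(C(=O)O1)[C@H]2[C@@H]3C(=O)OCC[Si](C)(C)C | intermediate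
30 | target gibberellin (3β,13,15-trihydroxy-16-methylidene 19,10-lactone 7-carboxylic acid; 15-hydroxyl on the side of the C9–C11–C12 bridge) | C=C1[C@@H](O)[C@]23C[C@@]1(O)CC[C@H]2[C@@]12CC[C@H](O)[C@@](C)(C(=O)O1)[C@H]2[C@@H]3C(=O)O | target

**Step count**
Total steps: 22. Longest linear sequence: 21 (steps 1 to 14 and 16 to 22; step 15 prepares the dienophile).

**Steps most likely to fail**

Step 18 (Proposed new method). The C13 carbanion may be protonated before it closes on C16 (net protodesilylation), or the silyl alkoxide may revert by retro-aldol opening of the C12–C13 bond. The fallback uses known chemistry, replaces the acyl shift by cutting and rejoining, sets out from 20 and comes back at 26. Diels–Alder reaction of 20 with the small ketene silyl acetal tert-butyl[(1-methoxyethenyl)oxy]dimethylsilane (toluene, 60 °C) should give the mixed-ketal cycloadduct F1 with the same regio- and facial sense. NaBH4 (MeOH, 0 °C) reduces the only ketone to the C16 alcohol F2. Bu4NF (1.1 equiv, THF, 0 °C) removes the silyl group of the mixed ketal, the C13 ketone forms with loss of methoxide, and retro-aldol cleavage of the C12–C16 bond follows; the dienolate should equilibrate to the conjugated 11-en-13-one with C9–H set under thermodynamic control (ring C cis-fused to ring B), giving the keto aldehyde enone F3. H2 with Pd/C (EtOAc) saturates the enone to the saturated keto aldehyde F4. SmI2 (THF, −78 °C) effects the intramolecular pinacol coupling of the C16 aldehyde with the C13 ketone and closes ring D as the 13,16-diol F5. Dess–Martin periodinane oxidises the secondary C16 alcohol to the 13-hydroxy-16-ketone F6, and Me3SiCl/imidazole (DMF) returns 26.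

Step 19. Methylene transfer may fail because the C16 carbonyl is flanked by two fully substituted oxygenated carbons, and the Lewis-acidic reagent may strip the silyl ether and trigger α-ketol isomerisation. The fallback is a two-stage Peterson olefination that sets out from 26 and comes back at 27: the small nucleophile Me3SiCH2Li with CeCl3 (THF, −78 °C) adds to C16 to give the β-hydroxysilane F7, and KH (THF, 0 °C → rt) induces syn-elimination to the exocyclic alkene 27.

Step 5. The secondary α-bromo ester may lose HBr instead of being substituted, and proton exchange between product and enolate may stall conversion or cause double alkylation. The fallback introduces the C18 methyl later; it sets out from 7 and comes back at 12. Dianion alkylation of 7 with methyl bromoacetate (primary electrophile, same conditions as step 5) gives the trans acetate keto acid F8. Organocerium addition of 10 with in situ lactonisation (as in step 6) gives the C4-unsubstituted butenyl lactone acid F9. LiN(i-Pr)2 (2.2 equiv, THF, −78 °C) followed by MeI methylates the lactone enolate at C4, while the carboxylate protects C6, and returns 12 as C4 epimers that converge in step 8.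

Further compounds
F1 | step 18 | mixed-ketal cycloadduct: as 23 but C13 bears OMe and OSi(t-Bu)Me2 | O=C1C(OC)(OC)[C@]23CC(OC)(O[Si](C)(C)C(C)(C)C)[C@H]1C=C2[C@@]12CC[C@H](O[Si](C)(C)C(C)(C)C)[C@@](C)(C(=O)O1)[C@H]2[C@@H]3C(=O)OCC[Si](C)(C)C
F2 | step 18 | C16 alcohol of F1 (C16 epimers) | OC1C(OC)(OC)[C@]23CC(OC)(O[Si](C)(C)C(C)(C)C)[C@H]1C=C2[C@@]12CC[C@H](O[Si](C)(C)C(C)(C)C)[C@@](C)(C(=O)O1)[C@H]2[C@@H]3C(=O)OCC[Si](C)(C)C
F3 | step 18 | keto aldehyde enone: C16 aldehyde on the C15 dimethyl ketal, ring C 11-en-13-one, 9β-H | O=CC(OC)(OC)[C@]23CC(=O)C=C[C@H]2[C@@]12CC[C@H](O[Si](C)(C)C(C)(C)C)[C@@](C)(C(=O)O1)[C@H]2[C@@H]3C(=O)OCC[Si](C)(C)C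
F4 | step 18 | saturated keto aldehyde | O=CC(OC)(OC)[C@]23CC(=O)CC[C@H]2[C@@]12CC[C@H](O[Si](C)(C)C(C)(C)C)[C@@](C)(C(=O)O1)[C@H]2[C@@H]3C(=O)OCC[Si](C)(C)C
F5 | step 18 | 13,16-diol with ring D closed (C16 epimers) | OC1C(OC)(OC)[C@]23C[C@@]1(O)CC[C@H]2[C@@]12CC[C@H](O[Si](C)(C)C(C)(C)C)[C@@](C)(C(=O)O1)[C@H]2[C@@H]3C(=O)OCC[Si](C)(C)C
F6 | step 18 | 13-hydroxy-16-ketone (26 without the trimethylsilyl group) | O=C1C(OC)(OC)[C@]23C[C@@]1(O)CC[C@H]2[C@@]12CC[C@H](O[Si](C)(C)C(C)(C)C)[C@@](C)(C(=O)O1)[C@H]2[C@@H]3C(=O)OCC[Si](C)(C)C
F7 | step 19 | β-hydroxysilane: 16-hydroxy-16-(trimethylsilylmethyl) adduct of 26 (C16 epimers) | C[Si](C)(C)CC1(O)C(OC)(OC)[C@]23C[C@@]1(O[Si](C)(C)C)CC[C@H]2[C@@]12CC[C@H](O[Si](C)(C)C(C)(C)C)[C@@](C)(C(=O)O1)[C@H]2[C@@H]3C(=O)OCC[Si](C)(C)C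
F8 | step 5 | (1S,2S)-6-benzyloxy-7-methoxy-2-(2-methoxy-2-oxoethyl)-3-oxoindane-1-carboxylic acid | COc1c3c(ccc1OCc4ccccc4)C(=O)[C@@H](CC(=O)OC)[C@@H]3C(=O)O
F9 | step 5 | C4-unsubstituted butenyl lactone acid (12 without the C4 methyl) | COc1c3c(ccc1OCc4ccccc4)[C@@]1(CCC=C)OC(=O)C[C@H]1[C@@H]3C(=O)O
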